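**Retrosynthetic overview**

1. Target 19 is 5-hydroxy-7-methoxy-6-prenyl-3-(2,4-dihydroxyphenyl)coumarin. The plan rests on the C3=C4 double bond of the pyranone ring C (C3 carries ring B, C4 is bonded to C4a of ring A) and on C4a being flanked by two oxygen-bearing carbons, C8a (O1) and C5 (OH), which are equivalent while C6 is still unsubstituted.
2. Late disconnections: the two ring B MOM ethers, then the C6–prenyl bond, taken back by aromatic Claisen rearrangement to a 5-O-(1,1-dimethylallyl) ether and so to 5-phenol 14.
3. Key disconnection: C3=C4 by ring-closing metathesis of the symmetric bis(2-arylacrylate) 12 of 5-methoxy-2-vinylresorcinol. Either ester closes ring C, and the surviving one is methanolysed to free O5.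
4. Diester 12 comes from diol 5 (from 2,4,6-trihydroxybenzaldehyde 1: O4-methylation, silylation, Wittig methylenation, desilylation) and acid 11 (from 2,4-dihydroxyphenylacetic acid 6: esterification, MOM protection, α-methylenation, saponification).
5. Ring order: rings A and B are bought; ring C is the only ring formed, in step 10.

Key step: step 10

Remark: the target has no stereocentre and its ring alkene is necessarily cis; 3-chloro-3-methylbut-1-yne (the hydrochlorination product of 2-methylbut-3-yn-2-ol) is taken as a purchased reagent.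

**Route**

Step 1
Reactants: 1 2,4,6-trihydroxybenzaldehyde
Product: 2 2,6-dihydroxy-4-methoxybenzaldehyde
Conditions: Me2SO4 (1.0 equiv), K2CO3 (1.0 equiv), acetone, rt
Reagents that add atoms: dimethyl sulfate, COS(=O)(=O)OC
Why: The 4-OH is the only hydroxyl not hydrogen-bonded to the formyl group and is the most acidic, so one equivalent of carbonate and a hard methylating agent should give selective Williamson O-methylation at O4 while the chelated 2- and 6-OH stay free.

Step 2
Reactants: 2 2,6-dihydroxy-4-methoxybenzaldehyde
Product: 3 2,6-bis(tert-butyldimethylsilyloxy)-4-methoxybenzaldehyde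
Conditions: TBSCl (2.5 equiv), imidazole (5 equiv), DMF, rt
Reagents that add atoms: tert-butyldimethylsilyl chloride, CC(C)(C)[Si](C)(C)Cl
Why: Imidazole-promoted silylation masks both acidic phenols so that the ylide of the next step is not quenched and the aldehyde is not deactivated as a phenoxide.

Step 3
Reactants: 3 2,6-bis(tert-butyldimethylsilyloxy)-4-methoxybenzaldehyde
Product: 4 1,3-bis(tert-butyldimethylsilyloxy)-5-methoxy-2-vinylbenzene
Conditions: Ph3PCH3Br (1.5 equiv), KOt-Bu (1.4 equiv), THF, 0 °C; then 3, 0 °C to rt
Reagents that add atoms: methyltriphenylphosphonium bromide, C[P+](c1ccccc1)(c1ccccc1)c1ccccc1.[Br-]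
Why: Wittig methylenation of an aromatic aldehyde with the small non-stabilised ylide should tolerate the two ortho silyloxy groups, and aryl silyl ethers are inert to the ylide.

Step 4
Reactants: 4 1,3-bis(tert-butyldimethylsilyloxy)-5-methoxy-2-vinylbenzene
Product: 5 5-methoxy-2-vinylbenzene-1,3-diol
Conditions: Bu4NF (2.2 equiv), AcOH (2.2 equiv), THF, 0 °C; used at once
Reagents that add atoms: none
Why: Fluoride cleaves both aryl O–Si bonds, and the acetic acid buffer keeps the electron-rich vinylresorcinol away from strongly basic or acidic medium in which it would oligomerise.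

Step 5
Reactants: 6 2,4-dihydroxyphenylacetic acid
Product: 7 methyl 2-(2,4-dihydroxyphenyl)acetate
Conditions: MeOH, H2SO4 (cat.), reflux
Reagents that add atoms: methanol, CO
Why: Fischer esterification in a large excess of methanol favours the open methyl ester over the benzofuranone lactone.

Step 6
Reactants: 7 methyl 2-(2,4-dihydroxyphenyl)acetate
Product: 8 methyl 2-[2,4-bis(methoxymethoxy)phenyl]acetate
Conditions: MOMCl (3 equiv), then i-Pr2NEt (4 equiv), CH2Cl2, 0 °C to rt
Reagents that add atoms: chloromethyl methyl ether, COCCl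
Why: Amine-mediated O-alkylation of both phenols gives acetal ethers that withstand the basic, ruthenium-catalysed and thermal steps ahead, and adding the electrophile before the base caps the ortho phenol before it can lactonise onto the ester.

Step 7
Reactants: 8 methyl 2-[2,4-bis(methoxymethoxy)phenyl]acetate
Product: 10 methyl 2-[2,4-bis(methoxymethoxy)phenyl]acrylate, via aldol adduct 9 (not isolated)
Conditions: (CH2O)n (3 equiv), K2CO3 (2 equiv), Bu4NI (cat.), toluene, 80 °C
Reagents that add atoms: paraformaldehyde (formaldehyde), C=O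
Why: Aldol addition of the arylacetate enolate to formaldehyde followed by E1cB loss of water is the standard α-methylenation of arylacetic esters to 2-arylacrylates.

Step 8
Reactants: 10 methyl 2-[2,4-bis(methoxymethoxy)phenyl]acrylate
Product: 11 2-[2,4-bis(methoxymethoxy)phenyl]acrylic acid
Conditions: LiOH·H2O (2 equiv), THF/H2O, 0 °C to rt; then 1 M HCl to pH 4, 0 °C
Reagents that add atoms: lithium hydroxide, [Li+].[OH-]
Why: Saponification at low temperature lets hydroxide attack the ester carbonyl faster than it adds to the acrylate, and cold acidification only to pH 4 keeps the MOM acetals.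

Step 9
Reactants: 5 5-methoxy-2-vinylbenzene-1,3-diol; 11 2-[2,4-bis(methoxymethoxy)phenyl]acrylic acid (2.3 equiv)
Product: 12 5-methoxy-2-vinyl-1,3-phenylene bis{2-[2,4-bis(methoxymethoxy)phenyl]acrylate}
Conditions: DIC (2.5 equiv), DMAP (0.2 equiv), CH2Cl2, 0 °C to rt
Reagents that add atoms: none
Why: Steglich esterification (carbodiimide activation, DMAP acyl transfer) acylates both equivalent phenols, so neither monoprotection nor a choice between the hydroxyls is needed.

Step 10
Reactants: 12 5-methoxy-2-vinyl-1,3-phenylene bis{2-[2,4-bis(methoxymethoxy)phenyl]acrylate}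
Product: 13 7-methoxy-3-[2,4-bis(methoxymethoxy)phenyl]-2-oxo-2H-chromen-5-yl 2-[2,4-bis(methoxymethoxy)phenyl]acrylate
Conditions: (H2IMes)Cl2Ru(=CH–C6H4-2-Oi-Pr) (second-generation Hoveyda–Grubbs catalyst, H2IMes = 1,3-dimesitylimidazolidin-2-ylidene; 10 mol % in two portions), toluene (0.005 M), 90 °C, Ar sparge
Reagents that add atoms: none
Why: This is an olefin ring-closing metathesis in which the catalyst exchanges at the vinyl group to give a ruthenium arylidene, which adds [2+2] across the methylene of one neighbouring 2-arylacrylate, and cycloreversion of the ruthenacyclobutane forms C3=C4 and a ruthenium methylidene that is turned over with loss of ethylene. The closest known reaction type is the ring-closing metathesis of 2-vinylphenyl acrylates and α-substituted acrylates to coumarins with N-heterocyclic-carbene ruthenium catalysts. Ring C is closed as a six-membered lactone by joining the benzylic carbon (future C4) to the acrylate α-carbon (future C3) across the aryl ester tether O1–C2, and the ring alkene is cis by necessity. No stereocentre is formed. The selectivity needed is ring closure over intermolecular metathesis of the styrene, which should be secured by high dilution, removal of ethylene, the conjugated six-membered product and the reluctance of electron-poor 1,1-disubstituted acrylates to homodimerise, while the choice of ester is irrelevant because the two are related by the mirror plane through C2 and C5 of the arene. The second ester has no partner once the vinyl group is consumed, and the prenyl group is deliberately absent at this stage so that no competing olefin is present.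

Step 11
Reactants: 13 7-methoxy-3-[2,4-bis(methoxymethoxy)phenyl]-2-oxo-2H-chromen-5-yl 2-[2,4-bis(methoxymethoxy)phenyl]acrylate
Product: 14 5-hydroxy-7-methoxy-3-[2,4-bis(methoxymethoxy)phenyl]-2H-chromen-2-one
Conditions: K2CO3 (1.5 equiv), MeOH/THF, 0 °C; then AcOH
Reagents that add atoms: none
Why: Methoxide transesterification cleaves the exocyclic aryl ester, while the lactone either survives or recloses on acidification because its cis C3=C4 geometry is fixed, so only the 5-phenol is unveiled and the released methyl ester 10 can be returned to step 8.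

Step 12
Reactants: 14 5-hydroxy-7-methoxy-3-[2,4-bis(methoxymethoxy)phenyl]-2H-chromen-2-one
Product: 15 7-methoxy-5-[(2-methylbut-3-yn-2-yl)oxy]-3-[2,4-bis(methoxymethoxy)phenyl]-2H-chromen-2-one
Conditions: 3-chloro-3-methylbut-1-yne (2 equiv), DBU (2 equiv), CuCl2·2H2O (1 mol %), MeCN, 0 °C to rt
Reagents that add atoms: 3-chloro-3-methylbut-1-yne, CC(C)(Cl)C#C
Why: Copper-catalysed propargylic substitution through a copper acetylide lets the phenoxide attack the tertiary carbon, the established way to make aryl 1,1-dimethylpropargyl ethers that direct displacement cannot deliver.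

Step 13
Reactants: 15 7-methoxy-5-[(2-methylbut-3-yn-2-yl)oxy]-3-[2,4-bis(methoxymethoxy)phenyl]-2H-chromen-2-one
Product: 16 7-methoxy-5-[(2-methylbut-3-en-2-yl)oxy]-3-[2,4-bis(methoxymethoxy)phenyl]-2H-chromen-2-one
Conditions: H2 (1 atm), Pd/CaCO3 poisoned with Pb(OAc)2 (Lindlar catalyst), quinoline, EtOAc, rt, stopped after one equivalent of H2; filtered and carried on crude
Reagents that add atoms: none
Why: Lindlar semihydrogenation should stop at the terminal alkene on the poisoned palladium surface and leave the conjugated trisubstituted C3=C4 bond and the aryl ether untouched.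

Step 14
Reactants: 16 7-methoxy-5-[(2-methylbut-3-en-2-yl)oxy]-3-[2,4-bis(methoxymethoxy)phenyl]-2H-chromen-2-one
Product: 18 5-hydroxy-7-methoxy-6-(3-methylbut-2-en-1-yl)-3-[2,4-bis(methoxymethoxy)phenyl]-2H-chromen-2-one, via dienone 17 (not isolated)
Conditions: PhNEt2, 120 °C
Reagents that add atoms: none
Why: The aromatic Claisen rearrangement ([3,3]-sigmatropic) transfers the allyl unit with inversion to C6, the only open ortho position of O5 since the other is the ring-fusion carbon C4a, and tautomerisation of the dienone restores the phenol while the amine solvent suppresses acid-catalysed chroman formation.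

Step 15
Reactants: 18 5-hydroxy-7-methoxy-6-(3-methylbut-2-en-1-yl)-3-[2,4-bis(methoxymethoxy)phenyl]-2H-chromen-2-one
Product: 19 3-(2,4-dihydroxyphenyl)-5-hydroxy-7-methoxy-6-(3-methylbut-2-en-1-yl)-2H-chromen-2-one
Conditions: 3 M aq HCl/MeOH (1:5), 45 °C, short reaction time with monitoring
Reagents that add atoms: none
Why: Acid-catalysed acetal exchange with methanol removes both MOM groups, and dilute acid, moderate temperature and short exposure are chosen so that the ortho-prenylphenol is not cyclised to the chroman.

**Compound list**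

1 | 2,4,6-trihydroxybenzaldehyde | O=Cc1c(O)cc(O)cc1O | starting material
2 | 2,6-dihydroxy-4-methoxybenzaldehyde | COc1cc(O)c(C=O)c(O)c1 | intermediate
3 | 2,6-bis(tert-butyldimethylsilyloxy)-4-methoxybenzaldehyde | COc1cc(O[Si](C)(C)C(C)(C)C)c(C=O)c(O[Si](C)(C)C(C)(C)C)c1 | intermediate
4 | 1,3-bis(tert-butyldimethylsilyloxy)-5-methoxy-2-vinylbenzene | COc1cc(O[Si](C)(C)C(C)(C)C)c(C=C)c(O[Si](C)(C)C(C)(C)C)c1 | intermediate
5 | 5-methoxy-2-vinylbenzene-1,3-diol | COc1cc(O)c(C=C)c(O)c1 | intermediate
6 | 2,4-dihydroxyphenylacetic acid | O=C(O)Cc1ccc(O)cc1O | starting material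
7 | methyl 2-(2,4-dihydroxyphenyl)acetate | COC(=O)Cc1ccc(O)cc1O | intermediate
8 | methyl 2-[2,4-bis(methoxymethoxy)phenyl]acetate | COC(=O)Cc1ccc(OCOC)cc1OCOC | intermediate
9 | methyl 3-hydroxy-2-[2,4-bis(methoxymethoxy)phenyl]propanoate (racemic aldol adduct, not isolated) | COC(=O)C(CO)c1ccc(OCOC)cc1OCOC | intermediate
10 | methyl 2-[2,4-bis(methoxymethoxy)phenyl]acrylate | COC(=O)C(=C)c1ccc(OCOC)cc1OCOC | intermediate
11 | 2-[2,4-bis(methoxymethoxy)phenyl]acrylic acid | OC(=O)C(=C)c1ccc(OCOC)cc1OCOC | intermediate
12 | 5-methoxy-2-vinyl-1,3-phenylene bis{2-[2,4-bis(methoxymethoxy)phenyl]acrylate} | COc1cc(OC(=O)C(=C)c2ccc(OCOC)cc2OCOC)c(C=C)c(OC(=O)C(=C)c2ccc(OCOC)cc2OCOC)c1 | intermediate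
13 | 7-methoxy-3-[2,4-bis(methoxymethoxy)phenyl]-2-oxo-2H-chromen-5-yl 2-[2,4-bis(methoxymethoxy)phenyl]acrylate | COc1cc(OC(=O)C(=C)c2ccc(OCOC)cc2OCOC)c2cc(-c3ccc(OCOC)cc3OCOC)c(=O)oc2c1 | intermediate
14 | 5-hydroxy-7-methoxy-3-[2,4-bis(methoxymethoxy)phenyl]-2H-chromen-2-one | COc1cc(O)c2cc(-c3ccc(OCOC)cc3OCOC)c(=O)oc2c1 | intermediate
15 | 7-methoxy-5-[(2-methylbut-3-yn-2-yl)oxy]-3-[2,4-bis(methoxymethoxy)phenyl]-2H-chromen-2-one | COc1cc(OC(C)(C)C#C)c2cc(-c3ccc(OCOC)cc3OCOC)c(=O)oc2c1 | intermediate
16 | 7-methoxy-5-[(2-methylbut-3-en-2-yl)oxy]-3-[2,4-bis(methoxymethoxy)phenyl]-2H-chromen-2-one | COc1cc(OC(C)(C)C=C)c2cc(-c3ccc(OCOC)cc3OCOC)c(=O)oc2c1 | intermediate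
17 | 7-methoxy-6-(3-methylbut-2-en-1-yl)-3-[2,4-bis(methoxymethoxy)phenyl]-2H-chromene-2,5(6H)-dione (racemic dienone, not isolated) | COC1=CC2=C(C=C(c3ccc(OCOC)cc3OCOC)C(=O)O2)C(=O)C1CC=C(C)C | intermediate
18 | 5-hydroxy-7-methoxy-6-(3-methylbut-2-en-1-yl)-3-[2,4-bis(methoxymethoxy)phenyl]-2H-chromen-2-one | COc1cc2oc(=O)c(-c3ccc(OCOC)cc3OCOC)cc2c(O)c1CC=C(C)C | intermediate
19 | 3-(2,4-dihydroxyphenyl)-5-hydroxy-7-methoxy-6-(3-methylbut-2-en-1-yl)-2H-chromen-2-one | COc1cc2oc(=O)c(-c3ccc(O)cc3O)cc2c(O)c1CC=C(C)C | target

**Step count**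

Total steps: 15.
Longest linear sequence: 11 steps (1 to 19 through steps 1–4 and 9–15; equally 6 to 19 through steps 5–15).

**Steps most likely to fail**

1. Step 10. The ruthenium arylidene, formed at a vinyl group flanked by two ortho esters, may fail to engage the hindered, electron-poor 1,1-disubstituted acrylate. The catalyst would then decompose or intermolecular styrene metathesis would take over. Fallback: the same C3=C4 bond would be made by condensation. The fallback sets out from 8 and 2. Saponification of 8 (LiOH, THF/H2O) would give 2-[2,4-bis(methoxymethoxy)phenyl]acetic acid F1. Perkin–Oglialoro condensation of F1 with aldehyde 2 (Ac2O, Et3N, 100 °C) should then give 7-methoxy-3-[2,4-bis(methoxymethoxy)phenyl]-2-oxo-2H-chromen-5-yl acetate F2, the second phenol being acetylated in the same pot. Methanolysis of the acetate (K2CO3, MeOH, 0 °C) comes back to the route at 14.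

2. Step 15. Acid-promoted addition of the free 5-OH across the protonated prenyl double bond (chroman formation), or hydration of that alkene, may outrun acetal cleavage. Fallback: the fallback sets out from 18, whose 5-OH would first be acylated (PivCl, Et3N, DMAP, CH2Cl2) to 7-methoxy-6-(3-methylbut-2-en-1-yl)-3-[2,4-bis(methoxymethoxy)phenyl]-2-oxo-2H-chromen-5-yl pivalate F3. With no free hydroxyl next to the prenyl group, the MOM ethers would be removed (HCl, MeOH, 45 °C) to give 3-(2,4-dihydroxyphenyl)-7-methoxy-6-(3-methylbut-2-en-1-yl)-2-oxo-2H-chromen-5-yl pivalate F4. Mild methanolysis of the pivalate (K2CO3, MeOH, then AcOH) comes back to the route at 19.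

3. Step 9. The free vinylresorcinol may oligomerise before it is acylated, the second and more hindered acylation may stall, or DMAP may trigger conjugate oligomerisation of the acrylic acid. Fallback: the free diol is avoided altogether. The fallback sets out from 11 and 4. Cyanuric fluoride and pyridine in CH2Cl2 would convert 11 into 2-[2,4-bis(methoxymethoxy)phenyl]acryloyl fluoride F5. Bis-silyl ether 4 would then be acylated directly with F5 under fluoride catalysis (Bu4NF, 10 mol %, MeCN, rt), each O–Si bond being exchanged for the ester, to come back to the route at 12.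

**Further compounds**

F1 | step 10 | 2-[2,4-bis(methoxymethoxy)phenyl]acetic acid | OC(=O)Cc1ccc(OCOC)cc1OCOC
F2 | step 10 | 7-methoxy-3-[2,4-bis(methoxymethoxy)phenyl]-2-oxo-2H-chromen-5-yl acetate | COc1cc(OC(C)=O)c2cc(-c3ccc(OCOC)cc3OCOC)c(=O)oc2c1
F3 | step 15 | 7-methoxy-6-(3-methylbut-2-en-1-yl)-3-[2,4-bis(methoxymethoxy)phenyl]-2-oxo-2H-chromen-5-yl pivalate | COc1cc2oc(=O)c(-c3ccc(OCOC)cc3OCOC)cc2c(OC(=O)C(C)(C)C)c1CC=C(C)C
F4 | step 15 | 3-(2,4-dihydroxyphenyl)-7-methoxy-6-(3-methylbut-2-en-1-yl)-2-oxo-2H-chromen-5-yl pivalate | COc1cc2oc(=O)c(-c3ccc(O)cc3O)cc2c(OC(=O)C(C)(C)C)c1CC=C(C)C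
F5 | step 9 | 2-[2,4-bis(methoxymethoxy)phenyl]acryloyl fluoride | C=C(C(F)=O)c1ccc(OCOC)cc1OCOC
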